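**Retrosynthetic overview**

- The route rests on the four adjacent ring methylenes C11–C14 of the 27-membered lactone (26 ring carbons and one ring oxygen). They are carried as the four carbons of a 2,5-disubstituted thiophene ring, and the sulfur is cut out at the end.
- Key disconnection C10–C11: the acid chloride at C10 acylates the free alpha carbon of the thiophene intramolecularly. This closes the only ring, a 2,5-bridged thiophenophane keto lactone.
- The open precursor is split at the ester C1–O into 12-(thiophen-2-yl)dodecan-1-ol (C11–C26) and sebacoyl chloride (C1–C10). The alcohol is split at C14–C15 into 2-thienyllithium and THP-protected 12-bromo-1-dodecanol.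
- After ring closure the C10 ketone is taken to CH2 by ionic hydrogenation, and Raney nickel then removes sulfur and saturates C11–C14.
- Ring order: thiophenophane macrocycle first (step 6); it becomes the plain monocyclic lactone when the thiophene is desulfurized (step 8).

Key step: step 6

Remark on the chemistry: the acetal carbon of the THP group (compounds 2 and 5) and the carbinol carbon of 11 form as racemates. Both centres are removed again, and the target has no stereocentre.

**Route**

Step 1
Reactants: 1 12-bromo-1-dodecanol
Product: 2 2-[(12-bromododecyl)oxy]tetrahydro-2H-pyran (racemic)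
Conditions: DHP (1.3 equiv), PPTS (cat.), CH2Cl2, rt
Reagents that add atoms: 3,4-dihydro-2H-pyran, C1=COCCC1
Why: Acid-catalysed addition of the alcohol to the enol ether (tetrahydropyranylation) should mask the hydroxyl against the organolithium of step 2; the acetal carbon forms racemic and is removed in step 3.

Step 2
Reactants: 3 thiophene; 2 2-[(12-bromododecyl)oxy]tetrahydro-2H-pyran
Product: 5 2-{[12-(thiophen-2-yl)dodecyl]oxy}tetrahydro-2H-pyran (racemic), via 2-thienyllithium 4 (not isolated)
Conditions: 3 (1.5 equiv), n-BuLi (1.4 equiv), THF, −78 → 0 °C; then 2, 0 → 50 °C
Reagents that add atoms: none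
Why: n-BuLi should deprotonate thiophene selectively at the alpha carbon, and the resulting 2-thienyllithium should displace bromide from the unhindered primary bromide in an SN2 alkylation, the THP acetal being inert to organolithiums.

Step 3
Reactants: 5 2-{[12-(thiophen-2-yl)dodecyl]oxy}tetrahydro-2H-pyran
Product: 6 12-(thiophen-2-yl)dodecan-1-ol
Conditions: TsOH·H2O (cat.), MeOH–THF, rt
Reagents that add atoms: none
Why: Acid-catalysed transacetalization to methanol (THP cleavage) should free the primary alcohol, the 2-alkylthiophene being stable to catalytic sulfonic acid at room temperature.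

Step 4
Reactants: 6 12-(thiophen-2-yl)dodecan-1-ol; 7 sebacoyl chloride (decanedioyl dichloride)
Product: 9 10-oxo-10-{[12-(thiophen-2-yl)dodecyl]oxy}decanoic acid, via ester acid chloride 8 (not isolated)
Conditions: 6 added slowly to 7 (5 equiv), pyridine, CH2Cl2, 0 °C → rt; then H2O–THF, pyridine, rt; 1 M HCl work-up, chromatography
Reagents that add atoms: water, O
Why: Nucleophilic acyl substitution (O-acylation) by inverse addition into a fivefold excess of the diacid chloride should engage only one end of the reagent; hydrolysis of the remaining COCl group then gives a half-ester acid that chromatography separates from sebacic acid and from traces of diester, so that the key step receives a pure monofunctional substrate.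

Step 5
Reactants: 9 10-oxo-10-{[12-(thiophen-2-yl)dodecyl]oxy}decanoic acid
Product: 8 12-(thiophen-2-yl)dodecyl 10-chloro-10-oxodecanoate
Conditions: (COCl)2 (1.5 equiv), DMF (cat.), CH2Cl2, 0 °C → rt; evaporation, toluene azeotrope, used crude at once
Reagents that add atoms: oxalyl chloride, ClC(=O)C(=O)Cl
Why: DMF-catalysed conversion of a carboxylic acid into its chloride with oxalyl chloride gives only gaseous by-products, and neither the alkyl ester nor the thiophene should react with the catalytic chloroiminium species at or below room temperature.

Step 6
Reactants: 8 12-(thiophen-2-yl)dodecyl 10-chloro-10-oxodecanoate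
Product: 10 2,5-bridged thiophenophane keto lactone (lactone of 10-[5-(12-hydroxydodecyl)thiophen-2-yl]-10-oxodecanoic acid)
Conditions: SnCl4 (3 equiv), CH2Cl2, 0 °C → rt, syringe-pump addition of 8 over ca. 20 h (final ca. 1 mM); cold 1 M HCl quench
Reagents that add atoms: none
Why: SnCl4 ionizes the acid chloride of 8 to an acylium ion at C10, the free alpha carbon of the thiophene (position 5, the future C11) attacks it in an electrophilic aromatic substitution, and loss of the proton from the sigma complex restores the thiophene and leaves the C10–C11 bond. The closest known reaction type is the high-dilution intramolecular Friedel–Crafts acylation of omega-(2-thienyl)alkanoyl chlorides to macrocyclic 2,5-thiophenophane ketones, here with a spectator ester in the tether. The single ring is closed end to end as a macrocyclization in which the ring carbon attacks the acyl carbon and the C=O stays exocyclic; it is 27-membered through the four thiophene carbons (26-membered through sulfur), and the 23-atom bridge spans the 2,5-positions without strain. No stereocentre is formed. The step needs alpha over beta substitution, which the intrinsic alpha preference of thiophene and the single free alpha position of the 2-alkylthiophene secure, and ring closure over chain growth, which slow addition into dilute Lewis acid secures by keeping the stationary concentration of 8 low. The acyl group of 10 deactivates the heterocycle against a second acylation, and the excess of SnCl4 compensates for complexation by the ester and ketone carbonyls.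

Step 7
Reactants: 10 2,5-bridged thiophenophane keto lactone
Product: 12 2,5-bridged thiophenophane lactone (lactone of 10-[5-(12-hydroxydodecyl)thiophen-2-yl]decanoic acid), via thienyl carbinol 11 (not isolated)
Conditions: Et3SiH (4 equiv), CF3CO2H–CH2Cl2, 0 °C → rt
Reagents that add atoms: none
Why: In this ionic hydrogenation the protonated thienyl ketone takes a hydride from the silane, the carbinol ionizes to a thiophene-stabilized cation that takes a second hydride, and the lactone is not reduced by silane and acid; any material whose thiophene ring is partly reduced to the thiolane would converge on the same product in step 8.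

Step 8
Reactants: 12 2,5-bridged thiophenophane lactone
Product: 13 26-hexacosanolide (oxacycloheptacosan-2-one)
Conditions: Raney Ni (W-2, washed neutral, large excess), H2 (1 atm), THF–EtOH, 50 °C
Reagents that add atoms: none
Why: Reductive desulfurization with Raney nickel should cleave both C–S bonds and saturate the released four-carbon unit, turning the thiophene into the C11–C14 tetramethylene, while the ester is untouched by neutral nickel at this temperature.

**Compound list**

1 | 12-bromo-1-dodecanol | OCCCCCCCCCCCCBr | starting material
2 | 2-[(12-bromododecyl)oxy]tetrahydro-2H-pyran (racemic) | BrCCCCCCCCCCCCOC1CCCCO1 | intermediate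
3 | thiophene | c1ccsc1 | starting material
4 | 2-thienyllithium | [Li]c1cccs1 | intermediate
5 | 2-{[12-(thiophen-2-yl)dodecyl]oxy}tetrahydro-2H-pyran (racemic) | s1cccc1CCCCCCCCCCCCOC2CCCCO2 | intermediate
6 | 12-(thiophen-2-yl)dodecan-1-ol | OCCCCCCCCCCCCc1cccs1 | intermediate
7 | sebacoyl chloride | ClC(=O)CCCCCCCCC(=O)Cl | starting material
8 | 12-(thiophen-2-yl)dodecyl 10-chloro-10-oxodecanoate | ClC(=O)CCCCCCCCC(=O)OCCCCCCCCCCCCc1cccs1 | intermediate
9 | 10-oxo-10-{[12-(thiophen-2-yl)dodecyl]oxy}decanoic acid | OC(=O)CCCCCCCCC(=O)OCCCCCCCCCCCCc1cccs1 | intermediate
10 | 2,5-bridged thiophenophane keto lactone | O=C1CCCCCCCCC(=O)c2ccc(s2)CCCCCCCCCCCCO1 | intermediate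
11 | thienyl carbinol lactone (racemic; 10 with C10 as CH–OH) | O=C1CCCCCCCCC(O)c2ccc(s2)CCCCCCCCCCCCO1 | intermediate
12 | 2,5-bridged thiophenophane lactone (C10 as CH2) | O=C1CCCCCCCCCc2ccc(s2)CCCCCCCCCCCCO1 | intermediate
13 | 26-hexacosanolide | O=C1CCCCCCCCCCCCCCCCCCCCCCCCCO1 | target

**Step count and risks**

Total step count: 8. Longest linear sequence: 8 steps, from 12-bromo-1-dodecanol (1).

Steps most likely to fail:

1. Step 6. Intermolecular acylation may outrun ring closure and give linear or cyclic oligomers, or the Lewis acid may be held by the ester carbonyl so that ionization stalls and the acid chloride decomposes. The fallback keeps the thiophene as the masked C11–C14 unit but reverses the order of the two connections, so that the ring is closed at the ester C–O bond. It sets out from alcohol 6. Acetylation (Ac2O, pyridine) gives 12-(thiophen-2-yl)dodecyl acetate F1. Intermolecular Friedel–Crafts acylation of its free alpha position with commercial methyl 10-chloro-10-oxodecanoate and SnCl4 in CH2Cl2 at 0 °C gives methyl 10-[5-(12-acetoxydodecyl)thiophen-2-yl]-10-oxodecanoate F2. LiOH in THF–MeOH–H2O removes the methyl ester and the acetate to give 10-[5-(12-hydroxydodecyl)thiophen-2-yl]-10-oxodecanoic acid F3. Yamaguchi macrolactonization follows: 2,4,6-trichlorobenzoyl chloride and Et3N in THF give the mixed 2,4,6-trichlorobenzoic anhydride F4, which is added slowly to DMAP in refluxing toluene at high dilution. This comes back to the route at compound 10.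

2. Step 7. Deoxygenation may stop at the carbinol or its trifluoroacetate, the thienyl cation may be captured by a second molecule instead of by hydride, or the acid may open the lactone. The fallback removes the carbonyl oxygen as a dithioacetal and sets out from 10. Ethane-1,2-dithiol and BF3·OEt2 in CH2Cl2 give the spiro 1,3-dithiolane of the keto lactone F5. Raney Ni in THF–EtOH under H2 then strips the dithiolane sulfur (Mozingo reduction) and the thiophene sulfur in one operation, arriving directly at compound 13 and bypassing 12.

3. Step 8. Hydrogenolysis may be incomplete and leave thiol or alkene residues, the product may be held on the nickel surface, or residual alkali in the nickel may cause alcoholysis of the lactone. The fallback removes sulfur from an open-chain carboxylate, which tolerates forcing basic conditions, and closes the lactone last; it sets out from 12. LiOH in THF–H2O opens the lactone to 10-[5-(12-hydroxydodecyl)thiophen-2-yl]decanoic acid F6. Raney Ni in aqueous Na2CO3–EtOH at reflux gives 26-hydroxyhexacosanoic acid F7. Yamaguchi macrolactonization through the mixed 2,4,6-trichlorobenzoic anhydride F8 (2,4,6-trichlorobenzoyl chloride, Et3N, THF; then slow addition to DMAP in refluxing toluene at high dilution) comes back to the route at compound 13.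

**Further compounds**

F1 | step 6 | 12-(thiophen-2-yl)dodecyl acetate | CC(=O)OCCCCCCCCCCCCc1cccs1
F2 | step 6 | methyl 10-[5-(12-acetoxydodecyl)thiophen-2-yl]-10-oxodecanoate | COC(=O)CCCCCCCCC(=O)c1ccc(s1)CCCCCCCCCCCCOC(C)=O
F3 | step 6 | 10-[5-(12-hydroxydodecyl)thiophen-2-yl]-10-oxodecanoic acid | OC(=O)CCCCCCCCC(=O)c1ccc(s1)CCCCCCCCCCCCO
F4 | step 6 | mixed anhydride of F3 with 2,4,6-trichlorobenzoic acid | O=C(OC(=O)CCCCCCCCC(=O)c1ccc(s1)CCCCCCCCCCCCO)c2c(Cl)cc(Cl)cc2Cl
F5 | step 7 | spiro 1,3-dithiolane of keto lactone 10 at C10 | O=C1CCCCCCCCC2(SCCS2)c3ccc(s3)CCCCCCCCCCCCO1
F6 | step 8 | 10-[5-(12-hydroxydodecyl)thiophen-2-yl]decanoic acid | OC(=O)CCCCCCCCCc1ccc(s1)CCCCCCCCCCCCO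
F7 | step 8 | 26-hydroxyhexacosanoic acid | OC(=O)CCCCCCCCCCCCCCCCCCCCCCCCCO
F8 | step 8 | mixed anhydride of F7 with 2,4,6-trichlorobenzoic acid | O=C(OC(=O)CCCCCCCCCCCCCCCCCCCCCCCCCO)c1c(Cl)cc(Cl)cc1Cl
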